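The numbers in the tables were generated by integration on assumed constants; noise was put on by code.

Late in the north-east and west runs the two products stand level: at 50 min, with the readings of both runs added hand by hand, the excess of left-handed product is 1.27%. Level is the zero of my scale, the racemic case, where left-handed product and right-handed product are made in a ratio of 1.

| flask | left-handed substrate | right-handed substrate | reagent | racemization catalyst | impurity | added ligand | remark | time |
|---|---|---|---|---|---|---|---|---|
| north-east | 0.40 M | 0.40 M | 4 equiv | 1.4 mol% | 1.1 mM | 19 mM | run made earlier |  |
| west | 0.40 M | 0.40 M | 4 equiv | 2.2 mol% | 1.1 mM | 19 mM | run made earlier |  |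
| flask | 0.40 M | 0.40 M | 4.00 equiv | 1 mol% | 1.1 mM | 19 mM |  | 50 min |

| run | time / min | left-handed product / % | right-handed product / % |
|---|---|---|---|
| north-east | 4.00 | 9 | 8 |
| north-east | 12.0 | 22 | 21 |
| north-east | 25.0 | 34 | 32 |
| north-east | 40.0 | 39 | 36 |
| north-east | 50.0 | 39 | 37 |
| west | 4.00 | 13 | 5 |
| west | 12.0 | 21 | 20 |
| west | 25.0 | 33 | 30 |
| west | 40.0 | 37 | 41 |
| west | 50.0 | 41 | 41 |

(scatter of a reading: 2 percentage points)

- reagent is single-handed; left-handed substrate and right-handed substrate are mirror images of each other, charged as a racemate, each of them at the stated concentration
- an excess is the difference of the two amounts in percent of their sum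
- an excess is below zero if the other one leads
- the handed part of reagent does not stay in what it makes, so the products of the two hands are mirror images too

1. excess of left-handed product over right-handed product in the product at 2.5 min
2. excess of left-handed product over right-handed product in the product at 50 min
3. part of the left-handed substrate and right-handed substrate charged together that has reacted at 50 min

The first instants are where the two hands can differ. From the readings at 4.00 min, added over both runs, I get 1.69: this is the lead ratio, the left-handed product made per right-handed product while both substrates stand near their charge, also called the selectivity factor. I take the reagent to attack each substrate in proportion to [reagent], so its charge cancels from the ratio. As an excess the lead ratio is 25.7%, and since four readings enter, its scatter is 11 percentage points.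

In the middle the lead has gone from the readings while much substrate remains, and at the end the excess stays near zero:

| time | excess, both runs added | reacted, mean of both runs |
|---|---|---|
| 4.00 min | 25.7% | 17.5% |
| 12.0 min | 2.38% | 42.0% |
| 50 min | 1.27% | 79.0% |

For this flask I commit to an excess near 25.7% at 2.5 min, near 1.27% at 50 min, and 79.0% reacted.

The forecast gives 3% (−4% to 14%) for the early excess, 2% (−3% to 8%) for the late excess, and 79% (72% to 85%) reacted. It parts from me on the early excess: “The 13/5 reading at 4 min is a single noisy point”.

The flask gives 22.3%, −0.0773% and 80.8%. The early excess stands above the top of the forecast's range; the other two lie inside theirs.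

    reagent + left-handed substrate → left-handed product (k = 0.0380 M⁻¹ min⁻¹)
    reagent + right-handed substrate → right-handed product (k = 0.0220 M⁻¹ min⁻¹)
    left-handed substrate + racemization catalyst ⇌ right-handed substrate + racemization catalyst, rate k3*[racemization catalyst]*[left-handed substrate] forward; the back reaction follows from the equilibrium constant (k = 2.60 M⁻¹ min⁻¹)
    racemization catalyst + impurity → spent catalyst (k = 4100 M⁻¹ min⁻¹)
    left-handed product ⇌ right-handed product (k = 0.0490 min⁻¹)
    racemization catalyst + added ligand ⇌ idle complex, settled at all times (K = 31.0 M⁻¹)

The lead ratio put this flask's early excess at 25.7%, which is 3.4 points from the 22.3% found, inside the scatter of 11 points. The neighbour flask has 1.00 equiv of reagent, a quarter of the charge here. The same reckoning, with [reagent] cancelled from the ratio, gives that neighbour flask the same 25.7%. That neighbour flask has reacted just 30.9% at 50 min, and its excess at 2.5 min is 23.3%.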